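The readings are simulated for an exercise; scatter was added.

4 questions stand on the dusk flask, and one quantity answers them: the fraction of the charged partner that ends as target.

all flasks: starting material 1.3 M

|  | partner | temperature | remark | time |
|---|---|---|---|---|
| dusk | 1.3 equiv | 25 °C | the very flask that is asked about, followed so far |  |
| autumn | 1.3 equiv | 20 °C | run made earlier |  |
| flask | 1.30 equiv | 25 °C |  | 12 h |

- dusk (time / h: target / %): 1.33: 3.2; 3.00: 9.1; 4.00: 11.7; 6.00: 14.2; 8.00: 16.0; 10.0: 16.3
- autumn (time / h: target / %): 1.33: 0.5; 3.00: 3.6; 4.00: 6.3; 6.00: 9.4; 8.00: 11.0; 10.0: 12.6

(each reading ± 0.3 percentage points)

- cedar: change nothing and wait 6.0 h more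
- alder: at 12 h take out 90% of the target then present, then wait 6.0 h
- oak: at 12 h raise the temperature by 20 K, then wait 6.0 h

* target, in percent of the starting material first charged, at 12 h
* which option adds most target ("none" when 2 percentage points or less is all one gets) (cedar / alder / oak / none)
* target present, with what was taken out counted in, in percent of the starting material first charged, after cedar
* target present, with what was taken out counted in, in percent of the starting material first charged, after alder

- what is taken out of target is counted as made
- the analysis behind the earlier runs scatters by 0.3 percentage points, standard deviation
- steps under discussion: starting material <-> open intermediate; partner -> second intermediate; open intermediate + second intermediate -> target; partner -> decomposed reagent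

1. Main step alone: open intermediate + second intermediate → target, with one partner behind each target. Partner is charged at 1.30 equiv, so starting material is the limiting reagent and the ceiling is 100%. The dusk run reads 16.3% at 10.0 h.

2. Adding partner → decomposed reagent: each partner step, as written, has partner alone on the left, so at one temperature a fixed share reaches second intermediate, whatever the amount. The target rate is taken to fall with partner. The dusk rise is 5.1 percentage points from 3.00 h to 6.00 h, then 2.1 points from 6.00 h to 10.0 h, which reads as a decay time of 2.98 h. The rate near 8.00 h times that time leaves a tail of 1.6 points, so the plateau reads 17.6%, with the scatter of the readings. Divided by the partner charge, this gives the partner yield, 13.5%.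

3. Adding the rest: the opening of starting material and the build-up of second intermediate appear as the early lag, 3.2% at 1.33 h. The autumn run, at 20 °C, rises 3.2 points from 6.00 h to 10.0 h, so temperature moves the pace; the share at a higher temperature is taken here as unchanged.

4. This reckoning gives 17.2% at 12 h, with 0.41 points of tail still to come. Cedar reaches 17.5%. Alder is reckoned the same, the last step being written one way. Oak, at the share taken as unchanged, collects that same tail, which stays under the margin of 2 points, so this reckoning chooses none.

The forecast gives 17.1%, 17.9% after cedar, 17.9% after alder and none, its cedar figure standing above this reckoning, and it says of alder: “The final step is irreversible, so removing target gains nothing.”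

The flask gives 17.1%, then 17.6% after cedar and 17.6% after alder. Oak adds 0.61 points, and the answer is none.

    starting material ⇌ open intermediate (K = 8.10, k = 6.20 × 10⁻⁵ s⁻¹, Ea = 91.0 kJ mol⁻¹, ΔH = 42.0 kJ mol⁻¹)
    partner → second intermediate (k = 1.10 × 10⁻⁵ s⁻¹, Ea = 106 kJ mol⁻¹)
    open intermediate + second intermediate → target (k = 0.00140 M⁻¹ s⁻¹, Ea = 75.0 kJ mol⁻¹)
    partner → decomposed reagent (k = 7.00 × 10⁻⁵ s⁻¹, Ea = 103 kJ mol⁻¹)
    (constants at 25 °C)

In this flask at 12.0 h, the half-life of partner by the step to decomposed reagent is 2.8 h, shorter than the 18 h by the step to second intermediate, which makes the share to second intermediate 13.6%. In the neighbouring flask with 0.330 equiv of partner, the partner yield of 13.5% and the part of the plateau reached by 12 h give 4.35%, and that flask holds 4.34% of target.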